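**Retrosynthetic overview**
1. Feature: each of the two identical benzene rings carries, ortho to its oxygen, the chain Ar–CH(CH3)–CH2–CH2–CH=C(CH3)2. The CH2–CH= bond joins a primary sp3 carbon to an alkenyl CH whose partner carbon bears two equal methyl groups. It can therefore be made last, twice in one flask, with no alkene geometry and no new stereocentre to control.
2. Target ⇒ O-demethylation ⇒ bis(methyl ether) ⇒ twofold nickel-electrocatalytic decarboxylative alkenylation ⇒ bis(N-acyloxyphthalimide) of the (S,S)-bis(4-arylpentanoic acid) + 1-bromo-2-methylprop-1-ene.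
3. Diacid ⇒ aryl–aryl bond para to each methoxy group (one-pot borylation/Suzuki homocoupling) ⇒ (S)-4-(5-bromo-2-methoxy-4-methylphenyl)pentanoic acid. Alkene geometry and enantiopurity are settled on a crystalline monomer, because an S,R dimer with its remote centres could hardly be removed later.
4. Bromo acid ⇒ carboxylate-directed iridium hydrogenation ⇒ (E)-4-arylpent-3-enoic acid ⇒ Wittig ⇒ aryl methyl ketone ⇒ Friedel–Crafts acetylation of 4-bromo-3-methylanisole.
5. No ring is formed at any stage: both benzene rings come with the starting bromide and are joined in step 4.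

Key step: step 6

Assumptions: the biaryl axis is flanked by only two ortho methyl groups and two ortho hydrogens, so it should rotate freely at room temperature and is not a stereo-element (the target SMILES shows none); the sense of induction in step 3 is taken by analogy with simpler (E)-4-arylpent-3-enoic acids, both ligand antipodes are available, and the one that gives the S acid is used.

**Step 1**
Reactants: 1 4-bromo-3-methylanisole
Product: 2 1-(5-bromo-2-methoxy-4-methylphenyl)ethan-1-one
Conditions: AcCl (1.2 equiv), AlCl3 (1.3 equiv), CH2Cl2, 0 °C; ice/HCl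
Reagents that add atoms: acetyl chloride, CC(=O)Cl
Why: Friedel–Crafts acylation, in which the methoxy group directs ortho because bromine holds its para position, only C6 (para to the methyl group) is open since C2 is wedged between OCH3 and CH3, and the low temperature keeps AlCl3 from cleaving the ether next to the new ketone.

**Step 2**
Reactants: 2 1-(5-bromo-2-methoxy-4-methylphenyl)ethan-1-one; 3 (2-carboxyethyl)triphenylphosphonium bromide
Product: 5 (E)-4-(5-bromo-2-methoxy-4-methylphenyl)pent-3-enoic acid, via phosphonium ylide 4 (not isolated)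
Conditions: 3 (1.6 equiv), KOtBu (3.3 equiv, added to the suspension of 2 and 3), THF, 0 °C → rt; cold 1 M HCl; acid–base extraction; recrystallisation
Reagents that add atoms: (2-carboxyethyl)triphenylphosphonium bromide (3), OC(=O)CC[P+](c1ccccc1)(c1ccccc1)c1ccccc1.[Br-]
Why: Wittig olefination with the carboxylate-bearing ylide 4, which is generated in the presence of the ketone so that it is trapped before it can shed acrylate, should place the aryl group trans to the CH2CO2K arm for steric reasons, and extraction removes Ph3PO and unchanged ketone while recrystallisation removes the Z isomer, which would be hydrogenated to the wrong enantiomer.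

**Step 3**
Reactants: 5 (E)-4-(5-bromo-2-methoxy-4-methylphenyl)pent-3-enoic acid
Product: 6 (S)-4-(5-bromo-2-methoxy-4-methylphenyl)pentanoic acid
Conditions: [Ir(cod)(SIPHOX)]BArF (1 mol %; SIPHOX = spirobiindane phosphine–oxazoline with P(3,5-tBu2C6H3)2, BArF = tetrakis[3,5-bis(trifluoromethyl)phenyl]borate), H2 (6 bar), NEt3 (1 equiv), MeOH, 25–45 °C; 1 M HCl; recrystallisation if chiral HPLC calls for it
Reagents that add atoms: none
Why: Carboxylate-directed iridium-catalysed asymmetric hydrogenation of a β,γ-unsaturated acid, in which the carboxylate binds the metal and fixes which face of the geometrically pure trisubstituted alkene meets the iridium dihydride in the spiro pocket, setting C4 as S, while the aryl bromide is inert to the cationic iridium hydride.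

**Step 4**
Reactants: 6 (S)-4-(5-bromo-2-methoxy-4-methylphenyl)pentanoic acid (two molecules); 7 bis(pinacolato)diboron
Product: 9 (4S,4'S)-4,4'-(4,4'-dimethoxy-6,6'-dimethylbiphenyl-3,3'-diyl)dipentanoic acid, via aryl pinacol boronate 8 (not isolated)
Conditions: 7 (0.55 equiv), Pd(dppf)Cl2 (5 mol %), K2CO3 (4 equiv), DMSO, 85 °C; 1 M HCl
Reagents that add atoms: none
Why: One-pot Miyaura borylation and Suzuki–Miyaura coupling (symmetrical biaryl synthesis), in which about half of the bromide becomes boronate 8 and the same palladium catalyst couples it to the remaining bromide under carbonate activation, the acid travels as its inert potassium carboxylate, only two ortho methyl groups flank the new bond, the stereocentres are untouched, and residual R monomer ends up almost wholly in the S,R dimer so that the chiral dimer is enriched statistically.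

**Step 5**
Reactants: 9 (4S,4'S)-4,4'-(4,4'-dimethoxy-6,6'-dimethylbiphenyl-3,3'-diyl)dipentanoic acid; 10 N-hydroxyphthalimide
Product: 11 bis(1,3-dioxoisoindolin-2-yl) (4S,4'S)-4,4'-(4,4'-dimethoxy-6,6'-dimethylbiphenyl-3,3'-diyl)dipentanoate
Conditions: 10 (2.3 equiv), DIC (2.4 equiv), DMAP (0.2 equiv), CH2Cl2, rt
Reagents that add atoms: N-hydroxyphthalimide (10), O=C1c2ccccc2C(=O)N1O
Why: Steglich-type carbodiimide esterification, in which DIC activates each carboxyl group, DMAP relays the acyl group to the N–OH oxygen of 10, and the neutral conditions leave the ethers and the remote stereocentres alone.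

**Step 6**
Reactants: 11 bis(1,3-dioxoisoindolin-2-yl) (4S,4'S)-4,4'-(4,4'-dimethoxy-6,6'-dimethylbiphenyl-3,3'-diyl)dipentanoate; 12 1-bromo-2-methylprop-1-ene
Product: 13 4,4'-dimethoxy-2,2'-dimethyl-5,5'-bis[(2S)-6-methylhept-5-en-2-yl]-1,1'-biphenyl
Conditions: 12 (6 equiv), NiCl2(glyme) (20 mol %), 2,2'-bipyridine (22 mol %), AgNO3 (0.6 equiv, plates silver metal on the cathode), n-Bu4NPF6 (0.1 M), dry DMF, Mg anode/reticulated vitreous carbon cathode, undivided cell, constant current at low current density, 5–6 F per mol of 11, rt; aq. NH4Cl
Reagents that add atoms: 1-bromo-2-methylprop-1-ene (12), CC(C)=CBr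
Why: The cathode reduces the divalent nickel–bipyridine complex to a low-valent species that inserts into the C–Br bond of 12, while single-electron transfer to each N-acyloxyphthalimide unit of 11 expels phthalimide anion and CO2 and leaves a primary CH2 radical. The alkenylnickel bromide traps that radical, reductive elimination from the resulting trivalent alkyl(alkenyl)nickel forges the CH2–CH= bond and returns monovalent nickel to the cathodic cycle, and magnesium dissolving at the anode balances the charge at a potential far too low to oxidise the anisole rings. This is the known nickel-electrocatalytic decarboxylative alkenylation of redox-active esters with alkenyl halides, a reductive cross-electrophile coupling, run here at two identical and mutually remote sites of one molecule. No ring is closed and no stereocentre is made, and the existing benzylic centres sit two saturated carbons from the radical site with no pathway to invert. The step needs radical capture by alkenylnickel to beat hydrogen abstraction, alkyl dimerisation and ester hydrolysis, which is served by the unhindered primary radical, a large excess of cheap volatile 12, the silver-coated cathode and a low current density that keeps the radical concentration small. Alkene geometry is no issue because the distal alkenyl carbon of 12 carries two methyl groups.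

**Step 7**
Reactants: 13 4,4'-dimethoxy-2,2'-dimethyl-5,5'-bis[(2S)-6-methylhept-5-en-2-yl]-1,1'-biphenyl
Product: 14 2,2'-dimethyl-5,5'-bis[(2S)-6-methylhept-5-en-2-yl]-1,1'-biphenyl-4,4'-diol (CNP0163343.1)
Conditions: NaSEt (10 equiv), DMF, 130 °C, argon; cold 1 M HCl to pH 5
Reagents that add atoms: none
Why: SN2 dealkylation of aryl methyl ethers by a soft thiolate, in which ethanethiolate attacks each O–CH3 carbon and expels the phenoxide, a basic and non-oxidising process that should spare the acid-sensitive trisubstituted alkenes and the non-acidic benzylic C–H bonds.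

**Compound list**
1 | 4-bromo-3-methylanisole | COc1ccc(Br)c(C)c1 | starting material
2 | 1-(5-bromo-2-methoxy-4-methylphenyl)ethan-1-one | CC(=O)c1cc(Br)c(C)cc1OC | intermediate
3 | (2-carboxyethyl)triphenylphosphonium bromide | OC(=O)CC[P+](c1ccccc1)(c1ccccc1)c1ccccc1.[Br-] | starting material
4 | potassium 3-(triphenylphosphoranylidene)propanoate (ylide, not isolated) | [K+].[O-]C(=O)CC=P(c1ccccc1)(c1ccccc1)c1ccccc1 | intermediate
5 | (E)-4-(5-bromo-2-methoxy-4-methylphenyl)pent-3-enoic acid | C/C(=C\CC(=O)O)c1cc(Br)c(C)cc1OC | intermediate
6 | (S)-4-(5-bromo-2-methoxy-4-methylphenyl)pentanoic acid | OC(=O)CC[C@H](C)c1cc(Br)c(C)cc1OC | intermediate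
7 | bis(pinacolato)diboron | CC1(C)OB(OC1(C)C)B1OC(C)(C)C(C)(C)O1 | starting material
8 | (S)-4-[2-methoxy-4-methyl-5-(4,4,5,5-tetramethyl-1,3,2-dioxaborolan-2-yl)phenyl]pentanoic acid (present as its potassium salt, not isolated) | OC(=O)CC[C@H](C)c1cc(B2OC(C)(C)C(C)(C)O2)c(C)cc1OC | intermediate
9 | (4S,4'S)-4,4'-(4,4'-dimethoxy-6,6'-dimethylbiphenyl-3,3'-diyl)dipentanoic acid | OC(=O)CC[C@H](C)c1cc(-c2cc([C@@H](C)CCC(=O)O)c(OC)cc2C)c(C)cc1OC | intermediate
10 | N-hydroxyphthalimide | O=C1c2ccccc2C(=O)N1O | starting material
11 | bis(1,3-dioxoisoindolin-2-yl) (4S,4'S)-4,4'-(4,4'-dimethoxy-6,6'-dimethylbiphenyl-3,3'-diyl)dipentanoate | O=C(ON1C(=O)c2ccccc2C1=O)CC[C@H](C)c1cc(-c2cc([C@@H](C)CCC(=O)ON3C(=O)c4ccccc4C3=O)c(OC)cc2C)c(C)cc1OC | intermediate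
12 | 1-bromo-2-methylprop-1-ene | CC(C)=CBr | starting material
13 | 4,4'-dimethoxy-2,2'-dimethyl-5,5'-bis[(2S)-6-methylhept-5-en-2-yl]-1,1'-biphenyl | CC(C)=CCC[C@H](C)c1cc(-c2cc([C@@H](C)CCC=C(C)C)c(OC)cc2C)c(C)cc1OC | intermediate
14 | 2,2'-dimethyl-5,5'-bis[(2S)-6-methylhept-5-en-2-yl]-1,1'-biphenyl-4,4'-diol | CC(C)=CCC[C@H](C)c1cc(-c2cc([C@@H](C)CCC=C(C)C)c(O)cc2C)c(C)cc1O | target

Total step count: 7. Longest linear sequence: 7 steps (1 → 14).

**Steps most likely to fail**

Step 6. The active esters may be reduced too early, followed by hydrogen abstraction (net decarboxylative reduction). Radical dimerisation, hydrolysis of the esters by magnesium salts and traces of water, and stalling after only one site has coupled are also possible. Every loss counts twice because both sites must react. The fallback replaces the radical coupling by a polar olefination and sets out from 9. BH3·SMe2 in THF should reduce both carboxyl groups to (4S,4'S)-4,4'-(4,4'-dimethoxy-6,6'-dimethylbiphenyl-3,3'-diyl)bis(pentan-1-ol) F1. Dess–Martin periodinane in CH2Cl2 should then give (4S,4'S)-4,4'-(4,4'-dimethoxy-6,6'-dimethylbiphenyl-3,3'-diyl)dipentanal F2. A twofold Wittig reaction with isopropyltriphenylphosphonium iodide and n-BuLi in THF installs both isopropylidene ends, and the sequence comes back to the route at 13.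

Step 2. The basic ylide may enolise the hindered ortho-methoxy ketone, the ylide may lose acrylate by retro-Michael fragmentation, and the control of alkene geometry may be insufficient. The fallback builds the alkene under thermodynamic control and sets out from 2.
- Corey–Chaykovsky methylenation (trimethylsulfonium iodide, NaH, DMSO/THF) should give racemic 2-(5-bromo-2-methoxy-4-methylphenyl)-2-methyloxirane F3.
- Meinwald rearrangement (BF3·OEt2, CH2Cl2, −78 °C) should give racemic 2-(5-bromo-2-methoxy-4-methylphenyl)propanal F4, whose stereocentre is erased in the next operation.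
- Decarboxylative Knoevenagel condensation with malonic acid in N-methylmorpholine at 95 °C passes through 2-[2-(5-bromo-2-methoxy-4-methylphenyl)propylidene]propanedioic acid F5.
- F5 deconjugates into the styrene position and loses CO2, and the sequence comes back to the route at 5.

Step 3. Facial selectivity may be poor, because the ortho-methoxy group twists the arene out of the alkene plane and may compete with the carboxylate for iridium. Slow turnover and double-bond migration before reduction are further risks. The fallback sets the centre by copper hydride conjugate reduction one carbon earlier, then homologates, and sets out from 2.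
- Horner–Wadsworth–Emmons reaction (triethyl phosphonoacetate, NaH, THF, reflux) and chromatographic removal of the Z isomer should give ethyl (E)-3-(5-bromo-2-methoxy-4-methylphenyl)but-2-enoate F6.
- Asymmetric conjugate reduction uses Cu(OAc)2, the DTBM-SEGPHOS antipode that delivers S, PMHS and t-BuOH in toluene, and should give ethyl (S)-3-(5-bromo-2-methoxy-4-methylphenyl)butanoate F7.
- LiOH in THF/water should give (S)-3-(5-bromo-2-methoxy-4-methylphenyl)butanoic acid F8.
- Arndt–Eistert homologation follows: oxalyl chloride with catalytic DMF gives (S)-3-(5-bromo-2-methoxy-4-methylphenyl)butanoyl chloride F9.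
- Diazomethane with NEt3 in Et2O then gives (S)-1-diazo-4-(5-bromo-2-methoxy-4-methylphenyl)pentan-2-one F10.
- Wolff rearrangement (silver benzoate AgO2CPh, NEt3, THF/water) leaves the stereocentre untouched, and the sequence comes back to the route at 6.

**Further compounds**
F1 | step 6 | (4S,4'S)-4,4'-(4,4'-dimethoxy-6,6'-dimethylbiphenyl-3,3'-diyl)bis(pentan-1-ol) | OCCC[C@H](C)c1cc(-c2cc([C@@H](C)CCCO)c(OC)cc2C)c(C)cc1OC
F2 | step 6 | (4S,4'S)-4,4'-(4,4'-dimethoxy-6,6'-dimethylbiphenyl-3,3'-diyl)dipentanal | O=CCC[C@H](C)c1cc(-c2cc([C@@H](C)CCC=O)c(OC)cc2C)c(C)cc1OC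
F3 | step 2 | 2-(5-bromo-2-methoxy-4-methylphenyl)-2-methyloxirane (racemic) | CC1(CO1)c1cc(Br)c(C)cc1OC
F4 | step 2 | 2-(5-bromo-2-methoxy-4-methylphenyl)propanal (racemic) | CC(C=O)c1cc(Br)c(C)cc1OC
F5 | step 2 | 2-[2-(5-bromo-2-methoxy-4-methylphenyl)propylidene]propanedioic acid (racemic) | CC(C=C(C(=O)O)C(=O)O)c1cc(Br)c(C)cc1OC
F6 | step 3 | ethyl (E)-3-(5-bromo-2-methoxy-4-methylphenyl)but-2-enoate | CCOC(=O)/C=C(\C)c1cc(Br)c(C)cc1OC
F7 | step 3 | ethyl (S)-3-(5-bromo-2-methoxy-4-methylphenyl)butanoate | CCOC(=O)C[C@H](C)c1cc(Br)c(C)cc1OC
F8 | step 3 | (S)-3-(5-bromo-2-methoxy-4-methylphenyl)butanoic acid | OC(=O)C[C@H](C)c1cc(Br)c(C)cc1OC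
F9 | step 3 | (S)-3-(5-bromo-2-methoxy-4-methylphenyl)butanoyl chloride | ClC(=O)C[C@H](C)c1cc(Br)c(C)cc1OC
F10 | step 3 | (S)-1-diazo-4-(5-bromo-2-methoxy-4-methylphenyl)pentan-2-one | [N-]=[N+]=CC(=O)C[C@H](C)c1cc(Br)c(C)cc1OC
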